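The numbers of this flask were drawn at random within sensible limits, and the outcome is calculated.

You asked for a quick number on what the four flasks will show when read at 1.5 h, with the hunch that more J simply buys a cleaner product.

    Q ⇌ X, rate k1*(cs1 - [X]) while solid is left; crystals form when [X] > cs1 (cs1 = 0.13 M, k1 = 0.0058 s⁻¹)
    X + J → X.J (k2 = 0.24 M⁻¹ s⁻¹)
    X + X.J → X.X.J (k3 = 0.10 M⁻¹ s⁻¹)
    G ⇌ X.J, rate k4*(cs4 - [X.J]) while solid is left; crystals form when [X.J] > cs4 (cs4 = 23 mM, k4 = 0.051 s⁻¹)
    Q + X.J → Q.X.J (k5 = 0.0058 M⁻¹ s⁻¹)

| flask | Q | J | time |
|---|---|---|---|
| south | 0.20 M | 0.200 M | 1.5 h |
| south-east | 0.20 M | 0.400 M | 1.5 h |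
| west | 0.20 M | 0.800 M | 1.5 h |
| east | 0.20 M | 1.50 M | 1.5 h |

- share of X.J in all that became X.J or X.X.J or Q.X.J for south, south-east, west, east, in this order
- how the row runs (falls all the way / rises, then falls / rises all the way / hardly changes / falls, then rises)

- a species is counted by the Q in it: one X.X.J or Q.X.J counts as two
- amounts and yields of X.J count G too
- given per volume of solution although it is solid: Q, G
- at the start none of Q is in solution
- "hardly changes" means that all values lie within two and a half points (for a concentration: within two and a half percent of the largest)
- run time (south): 1.5 h

I took your hunch as right in direction and tried to put a size on it. Q dissolves fastest while no X stands in solution, and at that pace the charge would take about 4.42 min, far shorter than the wait before reading, so I reckoned for the end state.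

I then followed one molecule of X to its fork: it meets J at 0.24 M⁻¹ s⁻¹ times the concentration of J, or dissolved X.J at 0.10 M⁻¹ s⁻¹ times the concentration of that. I put dissolved X.J at its solubility, 23 mM, because crystals take up any excess in about 19.6 s, shorter than the dissolving. The two ways are then equally likely when J stands at 9.58 mM. I call this the even-odds J: the solubility of X.J times the ratio of the two rate constants, a selectivity factor written as a concentration.

Summing the chances as J falls, the X lost to X.X.J comes to the even-odds J times ln(J charged / J left), and each X.X.J holds two Q. In south, where J and Q are charged alike, J falls until J left equals that loss, at 21.5 mM, so 21.5% of the Q goes to X.X.J. Taking J left as the charge minus the Q, I got 6.64% for south-east, 2.76% for west and 1.37% for east. For Q.X.J I took the time solid Q and dissolved X.J stand together, which gives 3.54%, a figure in which J does not appear. My row was therefore 75.0%, 89.8%, 93.7% and 95.1%, rising all the way.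

The forecast gave 70%, 86%, 90% and 92%, rises all the way, its south lower than mine, and of south it said that “X is left over once the solid has gone and it eats X.J”.

The flasks gave 72.8%, 87.5%, 92.0% and 93.7%, rises all the way. At 0.0403 h in south, X.X.J was taking dissolved X.J 3.1 times as fast as Q.X.J. South ended with J left at 2.84 times the even-odds J and east at 136 times, and X.X.J stood at 23.2% of the Q charged in south against 1.90% in east.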